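**Retrosynth­etic overview**

1. 22 ⇐ 21 ⇐ 20 by two late oxidations. Both rings (cyclohexene and cyclopentane) close together in one intramolecular Diels–Alder reaction of tetraenal 19, which forms C4–C5 and C3a–C7a and sets four stereocentres.
2. 19 ⇐ alkyne diol 14: the diene is built on the alkyne by a hydroxyl-directed syn-hydroalkenylation with linchpin 15 (C6–C7 bond, the new step), then a Suzuki coupling with styrylboronic acid.
3. 14 ⇐ aldehyde 7 + dienol ether 12 by an auxiliary-controlled vinylogous Mukaiyama aldol (C2–C3 bond, C3 stereocentre).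
4. 7 ⇐ epoxy alcohol 2 ⇐ (E)-pent-2-en-1-ol. The route is organised around the C2–O bond: it is made first by asymmetric epoxidation, relays its configuration to C1 by invertive alkynylation, directs step 9 as the free hydroxyl, and ends as the ketone oxygen.

Assumption: locants C1 to C7a in the text are the indene locants of target 22 (C2 ketone carbon; C4 carboxyl-bearing carbon; C5 styryl-bearing carbon; C6=C7 ring alkene).

**Route**

Step 1
Reactants: 1 (E)-pent-2-en-1-ol
Product: 2 ((2S,3S)-3-ethyloxiran-2-yl)methanol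
Conditions: Ti(OiPr)4 (5 mol %), L-(+)-diethyl tartrate (6 mol %), t-BuOOH, 4 Å MS, CH2Cl2, −20 °C
Reagents that add atoms: tert-butyl hydroperoxide, CC(C)(C)OO
Why: Sharpless asymmetric epoxidation: the Ti/L-(+)-tartrate catalyst transfers oxygen to one enantioface of the allylic alcohol to give the (2S,3S)-epoxide (typically ≥95% ee), creating the C–O bond that is carried through to the C2 ketone of 22.

Step 2
Reactants: 2 ((2S,3S)-3-ethyloxiran-2-yl)methanol; 3 but-1-yne
Product: 6 (2R,3S)-3-ethylhept-4-yne-1,2-diol, via lithium but-1-ynide 4 (not isolated), via diethyl(but-1-ynyl)aluminium 5 (not isolated)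
Conditions: 3, n-BuLi, toluene, 0 °C; Et2AlCl; then 2, 0 °C to rt; aq. potassium sodium tartrate
Reagents that add atoms: none
Why: Alkynylalane opening of the 2,3-epoxy alcohol (aluminium alkoxide-directed SN2 at C3 with inversion) gives the 1,2-diol and turns the epoxide C–O stereocentre into the (S)-configured C–C stereocentre that becomes C1 of 22.

Step 3
Reactants: 6 (2R,3S)-3-ethylhept-4-yne-1,2-diol
Product: 7 (S)-2-ethylhex-3-ynal
Conditions: NaIO4 on silica gel, CH2Cl2, rt; filter; solution used at once in step 6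
Reagents that add atoms: none
Why: Periodate glycol cleavage (Malaprade reaction) removes the terminal carbon; the oxygen installed in step 1 stays on the new aldehyde carbon, and the neutral anhydrous protocol keeps the α-stereocentre intact.

Step 4
Reactants: 8 (E)-2-ethylhex-2-enoic acid; 9 (S)-4-isopropyloxazolidin-2-one
Product: 11 (S)-3-[(E)-2-ethylhex-2-enoyl]-4-isopropyloxazolidin-2-one, via mixed pivalic anhydride 10 (not isolated)
Conditions: t-BuCOCl, Et3N, THF, −20 °C; then LiCl, 9, rt
Reagents that add atoms: none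
Why: Mixed-anhydride N-acylation of the oxazolidinone under mild LiCl/Et3N conditions leaves the E-alkene untouched; no stereocentre is formed.

Step 5
Reactants: 11 (S)-3-[(E)-2-ethylhex-2-enoyl]-4-isopropyloxazolidin-2-one
Product: 12 (S)-3-[(1E,3E)-1-(tert-butyldimethylsilyloxy)-2-ethylhexa-1,3-dien-1-yl]-4-isopropyloxazolidin-2-one
Conditions: NaN(SiMe3)2, t-BuMe2SiCl, THF, −78 °C
Reagents that add atoms: tert-butyldimethylsilyl chloride, CC(C)(C)[Si](C)(C)Cl
Why: γ-Deprotonation of the s-trans enoyl imide and O-silylation give the E,E vinylketene silyl N,O-acetal (Kobayashi-type reagent).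

Step 6
Reactants: 7 (S)-2-ethylhex-3-ynal; 12 (S)-3-[(1E,3E)-1-(tert-butyldimethylsilyloxy)-2-ethylhexa-1,3-dien-1-yl]-4-isopropyloxazolidin-2-one
Product: 13 (S)-3-[(2E,4S,5S,6S)-2,4,6-triethyl-5-hydroxydec-2-en-7-ynoyl]-4-isopropyloxazolidin-2-one
Conditions: TiCl4, CH2Cl2, −78 °C
Reagents that add atoms: none
Why: Vinylogous Mukaiyama aldol (Kobayashi type): the TiCl4-activated aldehyde attacks the γ-carbon of the dienol ether on the face away from the isopropyl group of the twisted oxazolidinone through an open anti transition state, so the reagent sets the ethyl-bearing stereocentre (C3 of 22) as S and the carbinol anti to it, and gives the E-enoyl unit directly.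

Step 7
Reactants: 13 (S)-3-[(2E,4S,5S,6S)-2,4,6-triethyl-5-hydroxydec-2-en-7-ynoyl]-4-isopropyloxazolidin-2-one
Product: 14 (2E,4S,5S,6S)-2,4,6-triethyldec-2-en-7-yne-1,5-diol
Conditions: NaBH4, THF/H2O, 0 °C to rt
Reagents that add atoms: none
Why: Hydride reduction of the N-acyl oxazolidinone (1,2-reduction) releases the allylic alcohol and the recoverable auxiliary without touching a stereocentre, and removes the base-sensitive imide before the palladium steps.

Step 8
Reactants: 3 but-1-yne
Product: 15 (E)-2-bromo-1-iodobut-1-ene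
Conditions: IBr, CH2Cl2, −78 °C to 0 °C, dark
Reagents that add atoms: iodine monobromide, BrI
Why: Electrophilic anti addition of IBr through an iodirenium ion (bromide opens at the substituted carbon) gives the E-dihalide, in which only the C–I bond reacts in step 9.

Step 9
Reactants: 14 (2E,4S,5S,6S)-2,4,6-triethyldec-2-en-7-yne-1,5-diol; 15 (E)-2-bromo-1-iodobut-1-ene
Product: 16 (2E,4S,5R,6S,7E,9E)-10-bromo-2,4,6,8-tetraethyldodeca-2,7,9-triene-1,5-diol
Conditions: Pd(OAc)2 (5 mol %), tri(2-furyl)phosphine (10 mol %), HCO2Na, 15 (1.5 equiv), DMF, 40 °C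
Reagents that add atoms: none
Why: Proposed new method: zerovalent palladium inserts into the C–I bond of 15 only (the C–Br bond is inert at 40 °C), the alkenylpalladium iodide is held by the C5 hydroxyl of 14 and adds syn across the alkyne with carbon going to the less hindered ethyl-bearing carbon and palladium to the carbon next to the branched C6 (five-membered Pd–O chelate), and formate then delivers hydride (loss of CO2) for C–H reductive elimination with retention, so the net result is a regio- and syn-selective hydroalkenylation that fixes the (7E) diene geometry; the closest known reaction type is the formate-driven reductive Heck hydroarylation or hydrovinylation of alkynes, which has not been shown for unactivated dialkyl alkynes or for a bromo-iodo-alkene partner.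

Step 10
Reactants: 16 (2E,4S,5R,6S,7E,9E)-10-bromo-2,4,6,8-tetraethyldodeca-2,7,9-triene-1,5-diol; 17 (E)-2-phenylvinylboronic acid
Product: 18 (2E,4S,5R,6S,7E,9E,11E)-2,4,6,8,10-pentaethyl-12-phenyldodeca-2,7,9,11-tetraene-1,5-diol
Conditions: Pd(OAc)2 (3 mol %), SPhos (6 mol %), K3PO4, THF/H2O, 50 °C
Reagents that add atoms: none
Why: Suzuki–Miyaura coupling of the hindered alkenyl bromide proceeds with retention at both alkenes and completes the all-E triene; free hydroxyls are tolerated.

Step 11
Reactants: 18 (2E,4S,5R,6S,7E,9E,11E)-2,4,6,8,10-pentaethyl-12-phenyldodeca-2,7,9,11-tetraene-1,5-diol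
Product: 20 (1S,2R,3S,3aR,4R,5S,7aR)-1,3,4,5,7-pentaethyl-2-hydroxy-5-[(E)-2-phenylethenyl]-2,3,3a,4,5,7a-hexahydro-1H-indene-4-carbaldehyde, via tetraenal 19 (not isolated)
Conditions: MnO2, CH2Cl2, rt; filter; toluene, BHT, 80 °C
Reagents that add atoms: none
Why: MnO2 oxidises only the primary allylic alcohol, and the resulting (E)-2-ethyl enal undergoes a thermal intramolecular Diels–Alder reaction through the CHO-endo transition state in which the C1–H and C3–H bonds lie in the planes of the diene and dienophile (allylic 1,3-strain), so the two S tether stereocentres select the same pair of π-faces and set C3a, C4, C5 and C7a in the trans-fused array; the tether carbinol is kept so that C1 and C3 cannot enolise while triene and enal coexist.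

Step 12
Reactants: 20 (1S,2R,3S,3aR,4R,5S,7aR)-1,3,4,5,7-pentaethyl-2-hydroxy-5-[(E)-2-phenylethenyl]-2,3,3a,4,5,7a-hexahydro-1H-indene-4-carbaldehyde
Product: 21 (1S,3S,3aR,4R,5S,7aR)-1,3,4,5,7-pentaethyl-2-oxo-5-[(E)-2-phenylethenyl]-2,3,3a,4,5,7a-hexahydro-1H-indene-4-carbaldehyde
Conditions: Dess–Martin periodinane, NaHCO3, CH2Cl2, 0 °C to rt
Reagents that add atoms: none
Why: Dess–Martin oxidation of the secondary alcohol under buffered conditions gives the ketone (the oxygen placed in step 1); the flanking ethyl groups are already in the all-trans arrangement expected to be the thermodynamic one, so enolisation should do no harm.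

Step 13
Reactants: 21 (1S,3S,3aR,4R,5S,7aR)-1,3,4,5,7-pentaethyl-2-oxo-5-[(E)-2-phenylethenyl]-2,3,3a,4,5,7a-hexahydro-1H-indene-4-carbaldehyde
Product: 22 (1S,3S,3aR,4R,5S,7aR)-1,3,4,5,7-pentaethyl-2-oxo-5-[(E)-2-phenylethenyl]-2,3,3a,4,5,7a-hexahydro-1H-indene-4-carboxylic acid
Conditions: NaClO2, NaH2PO4, 2-methyl-2-butene, t-BuOH/H2O, rt
Reagents that add atoms: sodium chlorite, [Na+].[O-]Cl=O
Why: Pinnick oxidation converts the hindered aldehyde on the quaternary carbon to the acid without touching the alkenes (hypochlorite is scavenged by 2-methyl-2-butene) and without acid that could lactonise the product.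

**Compound list**

1 | (E)-pent-2-en-1-ol | CC/C=C/CO | starting material
2 | ((2S,3S)-3-ethyloxiran-2-yl)methanol | OC[C@@H]1O[C@H]1CC | intermediate
3 | but-1-yne | CCC#C | starting material
4 | lithium but-1-ynide | [Li]C#CCC | intermediate
5 | diethyl(but-1-ynyl)aluminium | CC[Al](CC)C#CCC | intermediate
6 | (2R,3S)-3-ethylhept-4-yne-1,2-diol | OC[C@H](O)[C@@H](CC)C#CCC | intermediate
7 | (S)-2-ethylhex-3-ynal | O=C[C@@H](CC)C#CCC | intermediate
8 | (E)-2-ethylhex-2-enoic acid | CCC/C=C(\CC)C(=O)O | starting material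
9 | (S)-4-isopropyloxazolidin-2-one | CC(C)[C@H]1COC(=O)N1 | starting material
10 | (E)-2-ethylhex-2-enoic pivalic anhydride | CCC/C=C(\CC)C(=O)OC(=O)C(C)(C)C | intermediate
11 | (S)-3-[(E)-2-ethylhex-2-enoyl]-4-isopropyloxazolidin-2-one | CCC/C=C(\CC)C(=O)N1[C@@H](C(C)C)COC1=O | intermediate
12 | (S)-3-[(1E,3E)-1-(tert-butyldimethylsilyloxy)-2-ethylhexa-1,3-dien-1-yl]-4-isopropyloxazolidin-2-one | CC/C=C/C(/CC)=C(/O[Si](C)(C)C(C)(C)C)N1[C@@H](C(C)C)COC1=O | intermediate
13 | (S)-3-[(2E,4S,5S,6S)-2,4,6-triethyl-5-hydroxydec-2-en-7-ynoyl]-4-isopropyloxazolidin-2-one | CCC#C[C@H](CC)[C@@H](O)[C@@H](CC)/C=C(\CC)C(=O)N1[C@@H](C(C)C)COC1=O | intermediate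
14 | (2E,4S,5S,6S)-2,4,6-triethyldec-2-en-7-yne-1,5-diol | CCC#C[C@H](CC)[C@@H](O)[C@@H](CC)/C=C(\CC)CO | intermediate
15 | (E)-2-bromo-1-iodobut-1-ene | CC/C(Br)=C\I | intermediate
16 | (2E,4S,5R,6S,7E,9E)-10-bromo-2,4,6,8-tetraethyldodeca-2,7,9-triene-1,5-diol | CC/C(Br)=C\C(CC)=C\[C@H](CC)[C@@H](O)[C@@H](CC)/C=C(\CC)CO | intermediate
17 | (E)-2-phenylvinylboronic acid | OB(O)/C=C/c1ccccc1 | starting material
18 | (2E,4S,5R,6S,7E,9E,11E)-2,4,6,8,10-pentaethyl-12-phenyldodeca-2,7,9,11-tetraene-1,5-diol | CC/C(/C=C/c1ccccc1)=C\C(CC)=C\[C@H](CC)[C@@H](O)[C@@H](CC)/C=C(\CC)CO | intermediate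
19 | (2E,4S,5R,6S,7E,9E,11E)-2,4,6,8,10-pentaethyl-5-hydroxy-12-phenyldodeca-2,7,9,11-tetraenal | CC/C(/C=C/c1ccccc1)=C\C(CC)=C\[C@H](CC)[C@@H](O)[C@@H](CC)/C=C(\CC)C=O | intermediate
20 | (1S,2R,3S,3aR,4R,5S,7aR)-1,3,4,5,7-pentaethyl-2-hydroxy-5-[(E)-2-phenylethenyl]-2,3,3a,4,5,7a-hexahydro-1H-indene-4-carbaldehyde (trans ring fusion; OH cis to the C3 ethyl) | CCC1=C[C@@](/C=C/c2ccccc2)(CC)[C@](CC)(C=O)[C@@H]2[C@@H]1[C@H](CC)[C@@H](O)[C@H]2CC | intermediate
21 | (1S,3S,3aR,4R,5S,7aR)-1,3,4,5,7-pentaethyl-2-oxo-5-[(E)-2-phenylethenyl]-2,3,3a,4,5,7a-hexahydro-1H-indene-4-carbaldehyde | CCC1=C[C@@](/C=C/c2ccccc2)(CC)[C@](CC)(C=O)[C@@H]2[C@@H]1[C@H](CC)C(=O)[C@H]2CC | intermediate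
22 | (1S,3S,3aR,4R,5S,7aR)-1,3,4,5,7-pentaethyl-2-oxo-5-[(E)-2-phenylethenyl]-2,3,3a,4,5,7a-hexahydro-1H-indene-4-carboxylic acid | CCC1=C[C@@](/C=C/c2ccccc2)(CC)[C@](CC)(C(=O)O)[C@@H]2[C@@H]1[C@H](CC)C(=O)[C@H]2CC | target

**Step count and risk**

Total steps: 13. Longest linear sequence: 10 (steps 1, 2, 3, 6, 7, 9, 10, 11, 12, 13). Steps 4 and 5 (reagent 12) and step 8 (linchpin 15) are side branches.

The three steps most likely to fail:

Step 9 (the proposed new hydroalkenylation). The risks are premature reduction of the alkenylpalladium species by formate and incomplete regiocontrol. The fallback uses known chemistry, sets out from 14 and comes back at 16. Pd(PPh3)2Cl2-catalysed syn-hydrostannation of 14 with Bu3SnH (THF, rt) places tin on the less hindered alkyne carbon and gives (2E,4S,5S,6S,7E)-2,4,6-triethyl-8-(tributylstannyl)deca-2,7-diene-1,5-diol F1, which is purified from any regioisomer. Stille coupling of F1 with 15 at the C–I bond (Pd2(dba)3, AsPh3, CuI, DMF, rt) gives 16.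

Step 6 (vinylogous aldol). The risks are epimerisation of the α-alkynyl aldehyde 7 under TiCl4 and lower selectivity of the diethyl-substituted reagent; the sense of induction rests on the face-shielding model for this auxiliary. The fallback replaces the vinylogous aldol by an allylboration, sets out from 7 and comes back at 14. (E)-Pent-2-ene is metalated (n-BuLi, KOt-Bu, THF, −78 to −50 °C) and trapped with (−)-Ipc2BOMe and BF3·OEt2. The resulting (E)-pent-2-enyl-B(Ipc)2 adds to 7 at −78 °C through a chair transition state (Si-face attack, NaOH/H2O2 work-up) to give the anti homoallylic alcohol (3S,4S,5S)-3,5-diethylnon-1-en-6-yn-4-ol F2. Ozonolysis of the vinyl group (O3, CH2Cl2, −78 °C; Me2S; the alkyne is spared) gives (2R,3R,4S)-2,4-diethyl-3-hydroxyoct-5-ynal F3, which is not isolated but treated with Ph3P=C(Et)CO2Et (CH2Cl2, rt) to give ethyl (2E,4S,5S,6S)-2,4,6-triethyl-5-hydroxydec-2-en-7-ynoate F4. Reduction of F4 with i-Bu2AlH (CH2Cl2, −78 °C) gives 14.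

Step 11 (Diels–Alder). The risks are slow closure between two fully substituted carbons and endo/exo leakage. The fallback changes the cyclisation substrate to the ketone-tethered triene, sets out from 18 and comes back at 21. Both hydroxyls of 18 are oxidised at once with Dess–Martin periodinane (NaHCO3, CH2Cl2) to the keto enal (2E,4S,6S,7E,9E,11E)-2,4,6,8,10-pentaethyl-5-oxo-12-phenyldodeca-2,7,9,11-tetraenal F5. F5 is cyclised with its planar C2 tether carbon (toluene, 60 °C), followed by brief DBU treatment to equilibrate C1 and C3 to the all-trans ketone; the cycloadduct is 21.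

Further compounds

F1 | step 9 | (2E,4S,5S,6S,7E)-2,4,6-triethyl-8-(tributylstannyl)deca-2,7-diene-1,5-diol | CC/C(=C\[C@H](CC)[C@@H](O)[C@@H](CC)/C=C(\CC)CO)[Sn](CCCC)(CCCC)CCCC
F2 | step 6 | (3S,4S,5S)-3,5-diethylnon-1-en-6-yn-4-ol | CCC#C[C@H](CC)[C@@H](O)[C@@H](CC)C=C
F3 | step 6 | (2R,3R,4S)-2,4-diethyl-3-hydroxyoct-5-ynal | CCC#C[C@H](CC)[C@@H](O)[C@@H](CC)C=O
F4 | step 6 | ethyl (2E,4S,5S,6S)-2,4,6-triethyl-5-hydroxydec-2-en-7-ynoate | CCC#C[C@H](CC)[C@@H](O)[C@@H](CC)/C=C(\CC)C(=O)OCC
F5 | step 11 | (2E,4S,6S,7E,9E,11E)-2,4,6,8,10-pentaethyl-5-oxo-12-phenyldodeca-2,7,9,11-tetraenal | CC/C(/C=C/c1ccccc1)=C\C(CC)=C\[C@H](CC)C(=O)[C@@H](CC)/C=C(\CC)C=O
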